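**Retrosynthetic overview**
- The target comes from its tetrakis-MOM ether. The two different chain ends (CH2Cl and CHCl2) come from one hydroxy aldehyde, made by mono-reduction of a C2-symmetric dialdehyde; this is the only place where the symmetry is broken.
- The C2-symmetric saturated macrocycle comes from hydrogenation of an E,E-diene. The diene arises by head-to-tail olefin-metathesis cyclodimerization of one monomer, forming C5=C6 and C18=C19; the second of these closes the 22-membered ring. This is the only ring formed in the route, since both resorcinol rings are bought.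
- Enabling feature: the [7.7]paracyclophane core (bridges C1–C7 and C14–C20, resorcinol rings A and B) is C2-symmetric, so C5–C6 and C18–C19 are equivalent. The halves differ only by one chlorine at the far end of the butyl chains on C7 and C20. On each ring the two bridges sit para to each other, so one monomer cannot cyclize on itself.
- The monomer comes from anti-SN2' arylation of a (2S,3Z)-allylic picolinate with an aryl copper reagent made by lithiation between the two OMOM groups. This forms the aryl–C7 bond and sets C7 by 1,3-chirality transfer from (S)-but-3-yn-2-ol.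
- The arene arm comes from an Evans syn-aldol on 3,5-bis(methoxymethoxy)benzaldehyde (sets C1 and C2), then reduction, tosylation and allylation.

Key step: step 13

Assumption: the cyclophane is numbered as in the cylindrocyclophane family (C1/C14 carbamate-bearing benzylic carbons, C2/C15 methyl-bearing carbons, C7/C20 side-chain-bearing carbons bound to the ring carbon between the two oxygens); with this numbering the target is (1R,2S,7S,14R,15S,20S).

**Step 1**
Reactants: 1 3,5-dihydroxybenzaldehyde; 2 chloromethyl methyl ether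
Product: 3 3,5-bis(methoxymethoxy)benzaldehyde
Conditions: MOMCl, i-Pr2NEt, CH2Cl2, 0 °C → rt
Reagents that add atoms: 2 chloromethyl methyl ether, COCCl
Why: O-alkylation of both phenoxides (Williamson-type MOM protection) gives ethers that survive organometallic steps and later direct ortho-lithiation to the carbon between them.

**Step 2**
Reactants: 3 3,5-bis(methoxymethoxy)benzaldehyde; 4 (R)-4-benzyl-3-propionyloxazolidin-2-one
Product: 6 (R)-4-benzyl-3-[(2R,3R)-3-[3,5-bis(methoxymethoxy)phenyl]-3-hydroxy-2-methylpropanoyl]oxazolidin-2-one, via Z-boron enolate 5 (not isolated)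
Conditions: Bu2BOTf, i-Pr2NEt, CH2Cl2, 0 °C; then 3, −78 → 0 °C; pH 7 buffer, MeOH, 30% H2O2
Reagents that add atoms: 4 (R)-4-benzyl-3-propionyloxazolidin-2-one, CCC(=O)N1[C@H](Cc2ccccc2)COC1=O
Why: Evans syn-aldol reaction; the Z-boron enolate reacts through a Zimmerman–Traxler chair on the face opposite the benzyl group of the (R)-auxiliary, which sets C1 (R) and C2 (syn methyl, later S) together.

**Step 3**
Reactants: 6 aldol adduct; 7 tert-butyldimethylsilyl triflate
Product: 8 (R)-4-benzyl-3-[(2R,3R)-3-[3,5-bis(methoxymethoxy)phenyl]-3-(tert-butyldimethylsilyloxy)-2-methylpropanoyl]oxazolidin-2-one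
Conditions: TBSOTf, 2,6-lutidine, CH2Cl2, −78 → 0 °C
Reagents that add atoms: 7 tert-butyldimethylsilyl triflate, CC(C)(C)[Si](C)(C)OS(=O)(=O)C(F)(F)F
Why: Silylation of the hindered secondary benzylic alcohol blocks retro-aldol cleavage and gives a non-coordinating ether for the later lithiation.

**Step 4**
Reactants: 8 silylated aldol imide
Product: 9 (2S,3R)-3-[3,5-bis(methoxymethoxy)phenyl]-3-(tert-butyldimethylsilyloxy)-2-methylpropan-1-ol
Conditions: LiBH4, MeOH (1 equiv), THF, 0 °C
Reagents that add atoms: none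
Why: Reductive removal of the Evans auxiliary by hydride attack at the exocyclic imide carbonyl; the α-stereocentre is not enolized and the auxiliary is recovered.

**Step 5**
Reactants: 9 primary alcohol; 10 p-toluenesulfonyl chloride
Product: 11 (2S,3R)-3-[3,5-bis(methoxymethoxy)phenyl]-3-(tert-butyldimethylsilyloxy)-2-methylpropyl 4-methylbenzenesulfonate
Conditions: TsCl, Et3N, DMAP (cat.), CH2Cl2, 0 °C → rt
Reagents that add atoms: 10 p-toluenesulfonyl chloride, Cc1ccc(cc1)S(=O)(=O)Cl
Why: Sulfonylation of the only free hydroxyl activates C3 for carbon–carbon coupling.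

**Step 6**
Reactants: 11 tosylate; 12 allylmagnesium bromide
Product: 13 1-[(1R,2S)-1-(tert-butyldimethylsilyloxy)-2-methylhex-5-en-1-yl]-3,5-bis(methoxymethoxy)benzene
Conditions: allylMgBr (3 equiv), CuI (10 mol %), THF, −20 °C → rt
Reagents that add atoms: 12 allylmagnesium bromide, C=CC[Mg]Br
Why: Copper-catalysed coupling of a Grignard reagent with a primary tosylate (Fouquet–Schlosser type) adds C4, C5 and the terminal methylene; the C2 stereocentre is β to the reacting carbon and is untouched.

**Step 7**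
Reactants: 14 (S)-but-3-yn-2-ol; 15 4-bromo-1,1-dimethoxybutane
Product: 17 (S)-8,8-dimethoxyoct-3-yn-2-ol, via dilithio alkoxide acetylide 16 (not isolated)
Conditions: n-BuLi (2.1 equiv), THF, −78 → 0 °C; then 15, DMPU, NaI (cat.), rt
Reagents that add atoms: 15 4-bromo-1,1-dimethoxybutane, COC(OC)CCCBr
Why: SN2 alkylation of the dianion takes place at the acetylide carbon, which is far more nucleophilic than the lithium alkoxide; the carbinol centre is not involved.

**Step 8**
Reactants: 17 propargylic alcohol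
Product: 18 (2S,3Z)-8,8-dimethoxyoct-3-en-2-ol
Conditions: H2 (1 atm), Lindlar catalyst (Pd on CaCO3, poisoned with Pb(OAc)2), quinoline, EtOAc, rt
Reagents that add atoms: none
Why: Lindlar semihydrogenation adds hydrogen syn to the alkyne and gives the Z-alkene needed for clean 1,3-chirality transfer.

**Step 9**
Reactants: 18 Z-allylic alcohol; 19 picolinic acid
Product: 20 (2S,3Z)-8,8-dimethoxyoct-3-en-2-yl picolinate
Conditions: picolinic acid, DCC, DMAP, CH2Cl2, 0 °C → rt
Reagents that add atoms: 19 picolinic acid, OC(=O)c1ccccn1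
Why: Steglich esterification with retention at the carbinol carbon installs a chelating leaving group that promotes γ-selective anti substitution.

**Step 10**
Reactants: 13 arene arm (2.2 equiv); 20 allylic picolinate
Product: 24 5-[(1R,2S)-1-(tert-butyldimethylsilyloxy)-2-methylhex-5-en-1-yl]-2-[(2E,4R)-8,8-dimethoxyoct-2-en-4-yl]-1,3-bis(methoxymethoxy)benzene, via aryllithium 21 (not isolated), via arylmagnesium bromide 22 (not isolated), via bromomagnesium diarylcuprate 23 (not isolated)
Conditions: n-BuLi, THF, 0 °C; MgBr2·OEt2; CuBr·SMe2 (0.5 equiv per aryl), −40 °C; then 20, −40 → 0 °C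
Reagents that add atoms: 20 (2S,3Z)-8,8-dimethoxyoct-3-en-2-yl picolinate, C[C@H](OC(=O)c1ccccn1)/C=C\CCCC(OC)OC
Why: Directed ortho-lithiation between the two OMOM groups, then copper-mediated anti-SN2' substitution of the allylic picolinate; allylic 1,3-strain in the Z-alkene holds the carbinol hydrogen in the alkene plane, so aryl delivery anti to the chelated picolinate sets C7 and the E-propenyl group by 1,3-chirality transfer, and the unused aryl group returns as 13 on work-up.

**Step 11**
Reactants: 24 silyl ether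
Product: 25 (1R,2S)-1-{4-[(2E,4R)-8,8-dimethoxyoct-2-en-4-yl]-3,5-bis(methoxymethoxy)phenyl}-2-methylhex-5-en-1-ol
Conditions: Bu4NF, THF, 0 °C → rt
Reagents that add atoms: none
Why: Fluoride-induced desilylation; acetal, MOM ethers and both alkenes are inert to fluoride.

**Step 12**
Reactants: 25 benzylic alcohol; 26 trichloroacetyl isocyanate
Product: 28 (1R,2S)-1-{4-[(2E,4R)-8,8-dimethoxyoct-2-en-4-yl]-3,5-bis(methoxymethoxy)phenyl}-2-methylhex-5-en-1-yl carbamate, via N-trichloroacetyl carbamate 27 (not isolated)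
Conditions: Cl3CC(O)NCO, CH2Cl2, 0 °C; then K2CO3, MeOH, rt
Reagents that add atoms: 26 trichloroacetyl isocyanate, O=C=NC(=O)C(Cl)(Cl)Cl
Why: Addition of the alcohol to the acyl isocyanate followed by methanolysis of the trichloroacetyl group (Kocovsky carbamoylation) gives the primary carbamate with retention at C1.

**Step 13**
Reactants: 28 carbamate monomer (two molecules)
Product: 30 (1R,2S,5E,7R,14R,15S,18E,20R)-1,14-bis(carbamoyloxy)-7,20-bis(4,4-dimethoxybutyl)-2,15-dimethyl-9,13,22,26-tetrakis(methoxymethoxy)[7.7]paracyclophane-5,18-diene, via linear head-to-tail dimer 29 (not isolated)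
Conditions: second-generation Grubbs catalyst RuCl2(=CHPh)(H2IMes)(PCy3) (10 mol %), 1,4-benzoquinone (20 mol %), toluene (0.01 M), 60 °C, argon sparge
Reagents that add atoms: none
Why: Ruthenium-alkylidene olefin metathesis ([2+2] cycloaddition/cycloreversion cycles): the catalyst loads on the unhindered butenyl end (C5) of one molecule of 28 and cross-metathesizes onto the propenyl end (C6) of a second to give the head-to-tail dimer 29, which closes the 22-membered ring at the second C5=C6 pair, propene leaving twice. The closest known reaction type is the cross-metathesis/ring-closing-metathesis cyclodimerization of diene-bearing resorcinol monomers to [7.7]paracyclophanes. The one ring formed closes by macrocyclic ring-closing metathesis between C5 and C6; no new stereocentre arises, and the geometry of the two new alkenes does not matter because step 14 saturates them. The step needs head-to-tail pairing over head-to-head pairing and cyclic dimer over oligomer: the α-branched, aryl-flanked propenyl end cannot homocouple while butenyl homocoupling is reversible, the para relation of the two arms on each resorcinol ring rules out closure of a single monomer, and under reversible dilute conditions the strain-free C2-symmetric [7.7]paracyclophane is the thermodynamic sink. 1,4-Benzoquinone suppresses ruthenium hydride migration of the alkene next to C7.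

**Step 14**
Reactants: 30 macrocyclic diene
Product: 31 (1R,2S,7S,14R,15S,20S)-1,14-bis(carbamoyloxy)-7,20-bis(4,4-dimethoxybutyl)-2,15-dimethyl-9,13,22,26-tetrakis(methoxymethoxy)[7.7]paracyclophane
Conditions: H2 (1 atm), PtO2, EtOAc, rt
Reagents that add atoms: none
Why: Heterogeneous hydrogenation of the two disubstituted alkenes; platinum is a poor hydrogenolysis catalyst, so the benzylic carbamate C–O bonds should survive, and no stereocentre is touched (the C7/C20 descriptors change only through CIP priority).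

**Step 15**
Reactants: 31 bis(dimethyl acetal); 32 water
Product: 33 (1R,2S,7S,14R,15S,20S)-1,14-bis(carbamoyloxy)-2,15-dimethyl-9,13,22,26-tetrakis(methoxymethoxy)-7,20-bis(4-oxobutyl)[7.7]paracyclophane
Conditions: AcOH/THF/H2O (3:1:1), 40 °C
Reagents that add atoms: 32 water, O
Why: Mild acid hydrolysis of the aliphatic dimethyl acetals; aryl MOM ethers and the carbamates need much stronger acid.

**Step 16**
Reactants: 33 dialdehyde
Product: 34 (1R,2S,7S,14R,15S,20S)-1,14-bis(carbamoyloxy)-20-(4-hydroxybutyl)-2,15-dimethyl-9,13,22,26-tetrakis(methoxymethoxy)-7-(4-oxobutyl)[7.7]paracyclophane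
Conditions: NaBH4 (0.3 equiv), THF/EtOH, −40 °C; stopped at partial conversion, 33 recovered and resubmitted
Reagents that add atoms: none
Why: Statistical mono-reduction with a hydride deficit; the two aldehydes are equivalent by C2 symmetry and too far apart to influence each other, so only one mono-reduced product can form and it separates from 33 by polarity.

**Step 17**
Reactants: 34 hydroxy aldehyde; 35 CuCl2
Product: 37 (1R,2S,7S,14R,15S,20S)-1,14-bis(carbamoyloxy)-7-(4,4-dichlorobutyl)-20-(4-hydroxybutyl)-2,15-dimethyl-9,13,22,26-tetrakis(methoxymethoxy)[7.7]paracyclophane, via hydrazone 36 (not isolated)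
Conditions: N2H4·H2O (excess), MeOH/THF, 4 Å MS, rt, then evaporation; CuCl2 (6 equiv), Et3N, MeOH, 0 °C → rt
Reagents that add atoms: 35 CuCl2, Cl[Cu]Cl
Why: Takeda gem-dichlorination: CuCl2 oxidizes the aldehyde hydrazone to the diazoalkane, which is chlorinated twice with loss of N2; the alcohol, carbamates and MOM ethers are inert under these near-neutral conditions.

**Step 18**
Reactants: 37 dichloro alcohol; 38 lithium chloride
Product: 40 (1R,2S,7S,14R,15S,20S)-1,14-bis(carbamoyloxy)-20-(4-chlorobutyl)-7-(4,4-dichlorobutyl)-2,15-dimethyl-9,13,22,26-tetrakis(methoxymethoxy)[7.7]paracyclophane, via mesylate 39 (not isolated)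
Conditions: MsCl, Et3N, CH2Cl2, 0 °C; then LiCl, DMF, 50 °C
Reagents that add atoms: 38 lithium chloride, [Li+].[Cl-]
Why: Mesylation then SN2 displacement by chloride at the primary carbon; this avoids phosphorus halide reagents that could dehydrate the primary carbamates.

**Step 19**
Reactants: 40 tetrakis-MOM ether
Product: 41 CNP0310589.1
Conditions: HCl (3 M in MeOH), THF, rt → 40 °C
Reagents that add atoms: none
Why: Acid-catalysed acetal exchange removes the four aryl MOM groups; the benzylic carbamates resist ionization because the ring oxygens are meta to C1/C14, and the alkyl chlorides are acid-stable.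

**Compound list**
1 | 3,5-dihydroxybenzaldehyde | O=Cc1cc(O)cc(O)c1 | starting material
2 | chloromethyl methyl ether | COCCl | starting material
3 | 3,5-bis(methoxymethoxy)benzaldehyde | COCOc1cc(C=O)cc(OCOC)c1 | intermediate
4 | (R)-4-benzyl-3-propionyloxazolidin-2-one | CCC(=O)N1[C@H](Cc2ccccc2)COC1=O | starting material
5 | Z-dibutylboron enolate of 4 | C/C=C(\OB(CCCC)CCCC)N1[C@H](Cc2ccccc2)COC1=O | intermediate (not isolated)
6 | (R)-4-benzyl-3-[(2R,3R)-3-[3,5-bis(methoxymethoxy)phenyl]-3-hydroxy-2-methylpropanoyl]oxazolidin-2-one | COCOc1cc(cc(OCOC)c1)[C@H](O)[C@@H](C)C(=O)N1[C@H](Cc2ccccc2)COC1=O | intermediate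
7 | tert-butyldimethylsilyl triflate | CC(C)(C)[Si](C)(C)OS(=O)(=O)C(F)(F)F | starting material
8 | TBS ether of 6, (2R,3R) | COCOc1cc(cc(OCOC)c1)[C@H](O[Si](C)(C)C(C)(C)C)[C@@H](C)C(=O)N1[C@H](Cc2ccccc2)COC1=O | intermediate
9 | (2S,3R)-3-[3,5-bis(methoxymethoxy)phenyl]-3-(tert-butyldimethylsilyloxy)-2-methylpropan-1-ol | COCOc1cc(cc(OCOC)c1)[C@H](O[Si](C)(C)C(C)(C)C)[C@@H](C)CO | intermediate
10 | p-toluenesulfonyl chloride | Cc1ccc(cc1)S(=O)(=O)Cl | starting material
11 | tosylate of 9, (2S,3R) | COCOc1cc(cc(OCOC)c1)[C@H](O[Si](C)(C)C(C)(C)C)[C@@H](C)COS(=O)(=O)c1ccc(C)cc1 | intermediate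
12 | allylmagnesium bromide | C=CC[Mg]Br | starting material
13 | 1-[(1R,2S)-1-(tert-butyldimethylsilyloxy)-2-methylhex-5-en-1-yl]-3,5-bis(methoxymethoxy)benzene | COCOc1cc(cc(OCOC)c1)[C@H](O[Si](C)(C)C(C)(C)C)[C@@H](C)CCC=C | intermediate
14 | (S)-but-3-yn-2-ol | C[C@H](O)C#C | starting material
15 | 4-bromo-1,1-dimethoxybutane | COC(OC)CCCBr | starting material
16 | dilithio alkoxide acetylide of 14 | C[C@H](O[Li])C#C[Li] | intermediate (not isolated)
17 | (S)-8,8-dimethoxyoct-3-yn-2-ol | C[C@H](O)C#CCCCC(OC)OC | intermediate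
18 | (2S,3Z)-8,8-dimethoxyoct-3-en-2-ol | C[C@H](O)/C=C\CCCC(OC)OC | intermediate
19 | picolinic acid | OC(=O)c1ccccn1 | starting material
20 | (2S,3Z)-8,8-dimethoxyoct-3-en-2-yl picolinate | C[C@H](OC(=O)c1ccccn1)/C=C\CCCC(OC)OC | intermediate
21 | aryllithium from 13 (Li on the ring carbon between the two OMOM groups) | [Li]c1c(OCOC)cc(cc1OCOC)[C@H](O[Si](C)(C)C(C)(C)C)[C@@H](C)CCC=C | intermediate (not isolated)
22 | arylmagnesium bromide from 21 | Br[Mg]c1c(OCOC)cc(cc1OCOC)[C@H](O[Si](C)(C)C(C)(C)C)[C@@H](C)CCC=C | intermediate (not isolated)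
23 | bromomagnesium diarylcuprate from 22 | [Mg+]Br.[Cu-](c1c(OCOC)cc(cc1OCOC)[C@H](O[Si](C)(C)C(C)(C)C)[C@@H](C)CCC=C)c1c(OCOC)cc(cc1OCOC)[C@H](O[Si](C)(C)C(C)(C)C)[C@@H](C)CCC=C | intermediate (not isolated)
24 | 5-[(1R,2S)-1-(tert-butyldimethylsilyloxy)-2-methylhex-5-en-1-yl]-2-[(2E,4R)-8,8-dimethoxyoct-2-en-4-yl]-1,3-bis(methoxymethoxy)benzene | C/C=C/[C@@H](CCCC(OC)OC)c1c(OCOC)cc(cc1OCOC)[C@H](O[Si](C)(C)C(C)(C)C)[C@@H](C)CCC=C | intermediate
25 | (1R,2S)-1-{4-[(2E,4R)-8,8-dimethoxyoct-2-en-4-yl]-3,5-bis(methoxymethoxy)phenyl}-2-methylhex-5-en-1-ol | C/C=C/[C@@H](CCCC(OC)OC)c1c(OCOC)cc(cc1OCOC)[C@H](O)[C@@H](C)CCC=C | intermediate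
26 | trichloroacetyl isocyanate | O=C=NC(=O)C(Cl)(Cl)Cl | starting material
27 | N-trichloroacetyl carbamate of 25 | C/C=C/[C@@H](CCCC(OC)OC)c1c(OCOC)cc(cc1OCOC)[C@H](OC(=O)NC(=O)C(Cl)(Cl)Cl)[C@@H](C)CCC=C | intermediate (not isolated)
28 | carbamate of 25 (monomer), (1R,2S) at the arm, (4R,2E) at the octenyl group | C/C=C/[C@@H](CCCC(OC)OC)c1c(OCOC)cc(cc1OCOC)[C@H](OC(N)=O)[C@@H](C)CCC=C | intermediate
29 | linear head-to-tail dimer of 28 (one new E C5=C6 alkene, one propenyl and one butenyl end) | C/C=C/[C@@H](CCCC(OC)OC)c1c(OCOC)cc(cc1OCOC)[C@H](OC(N)=O)[C@@H](C)CC/C=C/[C@@H](CCCC(OC)OC)c1c(OCOC)cc(cc1OCOC)[C@H](OC(N)=O)[C@@H](C)CCC=C | intermediate (not isolated)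
30 | (1R,2S,5E,7R,14R,15S,18E,20R)-[7.7]paracyclophane-5,18-diene, bis-carbamate, bis(dimethyl acetal), tetrakis-MOM ether | C[C@H]1CC/C=C/[C@@H](CCCC(OC)OC)c2c(OCOC)cc(cc2OCOC)[C@H](OC(N)=O)[C@@H](C)CC/C=C/[C@@H](CCCC(OC)OC)c2c(OCOC)cc(cc2OCOC)[C@@H]1OC(N)=O | intermediate
31 | (1R,2S,7S,14R,15S,20S) saturated [7.7]paracyclophane, bis-carbamate, bis(dimethyl acetal), tetrakis-MOM ether | C[C@H]1CCCC[C@@H](CCCC(OC)OC)c2c(OCOC)cc(cc2OCOC)[C@H](OC(N)=O)[C@@H](C)CCCC[C@@H](CCCC(OC)OC)c2c(OCOC)cc(cc2OCOC)[C@@H]1OC(N)=O | intermediate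
32 | water | O | starting material
33 | C2-symmetric dialdehyde, 7,20-bis(4-oxobutyl) | C[C@H]1CCCC[C@@H](CCCC=O)c2c(OCOC)cc(cc2OCOC)[C@H](OC(N)=O)[C@@H](C)CCCC[C@@H](CCCC=O)c2c(OCOC)cc(cc2OCOC)[C@@H]1OC(N)=O | intermediate
34 | hydroxy aldehyde, 20-(4-hydroxybutyl)-7-(4-oxobutyl) | C[C@H]1CCCC[C@@H](CCCCO)c2c(OCOC)cc(cc2OCOC)[C@H](OC(N)=O)[C@@H](C)CCCC[C@@H](CCCC=O)c2c(OCOC)cc(cc2OCOC)[C@@H]1OC(N)=O | intermediate
35 | CuCl2 | Cl[Cu]Cl | starting material
36 | hydrazone of 34 | C[C@H]1CCCC[C@@H](CCCCO)c2c(OCOC)cc(cc2OCOC)[C@H](OC(N)=O)[C@@H](C)CCCC[C@@H](CCCC=NN)c2c(OCOC)cc(cc2OCOC)[C@@H]1OC(N)=O | intermediate (not isolated)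
37 | dichloro alcohol, 7-(4,4-dichlorobutyl)-20-(4-hydroxybutyl) | C[C@H]1CCCC[C@@H](CCCCO)c2c(OCOC)cc(cc2OCOC)[C@H](OC(N)=O)[C@@H](C)CCCC[C@@H](CCCC(Cl)Cl)c2c(OCOC)cc(cc2OCOC)[C@@H]1OC(N)=O | intermediate
38 | lithium chloride | [Li+].[Cl-] | starting material
39 | mesylate of 37 | C[C@H]1CCCC[C@@H](CCCCOS(C)(=O)=O)c2c(OCOC)cc(cc2OCOC)[C@H](OC(N)=O)[C@@H](C)CCCC[C@@H](CCCC(Cl)Cl)c2c(OCOC)cc(cc2OCOC)[C@@H]1OC(N)=O | intermediate (not isolated)
40 | tetrakis-MOM ether of the target | C[C@H]1CCCC[C@@H](CCCCCl)c2c(OCOC)cc(cc2OCOC)[C@H](OC(N)=O)[C@@H](C)CCCC[C@@H](CCCC(Cl)Cl)c2c(OCOC)cc(cc2OCOC)[C@@H]1OC(N)=O | intermediate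
41 | CNP0310589.1, (1R,2S,7S,14R,15S,20S) | C[C@H]1CCCC[C@@H](CCCCCl)c2c(O)cc(cc2O)[C@H](OC(N)=O)[C@@H](C)CCCC[C@@H](CCCC(Cl)Cl)c2c(O)cc(cc2O)[C@@H]1OC(N)=O | target

**Step count**
Total: 19 steps. Longest linear sequence: 16 steps (steps 1–6 and 10–19).

**Steps most likely to fail**

Step 13. The α-branched propenyl end, flanked by the 2,6-bis(methoxymethoxy)aryl group, may fail to enter the catalytic cycle, leaving only reversible butenyl homocoupling and oligomerization; ruthenium hydrides may also migrate the alkene next to C7. The fallback replaces alkene by alkyne metathesis, where the reacting carbon is linear and less shielded. It sets out from 24 and comes back at 31. Ozonolysis of both alkenes of 24 (O3, CH2Cl2/MeOH, −78 °C; PPh3) would give the dialdehyde F1. Ohira–Bestmann homologation (dimethyl (1-diazo-2-oxopropyl)phosphonate, K2CO3, MeOH, 0 °C) would give the bis(terminal alkyne) F2. Double C-methylation (n-BuLi, THF, −78 °C; MeI) would give the methyl-capped diyne F3. Bu4NF would give the alcohol F4. Cl3CC(O)NCO followed by K2CO3/MeOH would lead through the N-trichloroacetyl carbamate F5 to the diyne carbamate F6. Alkyne metathesis cyclodimerization (molybdenum alkylidyne Mo(≡CC6H4OMe-4)(OSiPh3)3, 5 Å MS, toluene, 80 °C) would give the cyclic diyne F7 with loss of but-2-yne. Full hydrogenation (H2, PtO2, EtOAc) would give 31.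

Step 10. The hindered aryl copper reagent may attack the α- instead of the γ-carbon, transfer incompletely, or lose 1,3-chirality transfer. The fallback uses directed syn delivery on the E-isomer instead of anti attack on the Z-isomer. It sets out from 17 and comes back at 24. Trans-reduction of 17 (NaAlH2(OCH2CH2OMe)2, THF, 0 °C) would give (2S,3E)-8,8-dimethoxyoct-3-en-2-ol F8. Esterification with 2-(diphenylphosphino)benzoic acid (DCC, DMAP) would give the ortho-diphenylphosphinobenzoate F9. The Grignard reagent 22 with CuBr·SMe2 (0.5 equiv) in Et2O at rt should then be delivered syn to the phosphine-bound leaving group at the γ-carbon, which from the (S,E)-substrate gives the same C7 configuration and E-propenyl group as in 24.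

Step 17. Azine formation during hydrazone preparation, incomplete oxidation–chlorination, or elimination to a vinyl chloride may erode the gem-dichlorination. The fallback is deoxygenative chlorination. It sets out from 34 and comes back at 40. Triphenyl phosphite–chlorine ((PhO)3P, Cl2, Et3N, CH2Cl2, −78 °C → rt) converts aldehydes to gem-dichlorides and primary alcohols to chlorides, so 34 would go to 40 in one operation, replacing steps 17 and 18. Base would be kept to the minimum to limit dehydration of the primary carbamates.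

**Further compounds**
F1 | step 13 | dialdehyde from ozonolysis of 24 | O=C[C@@H](CCCC(OC)OC)c1c(OCOC)cc(cc1OCOC)[C@H](O[Si](C)(C)C(C)(C)C)[C@@H](C)CCC=O
F2 | step 13 | bis(terminal alkyne) | C#C[C@@H](CCCC(OC)OC)c1c(OCOC)cc(cc1OCOC)[C@H](O[Si](C)(C)C(C)(C)C)[C@@H](C)CCC#C
F3 | step 13 | methyl-capped diyne | CC#C[C@@H](CCCC(OC)OC)c1c(OCOC)cc(cc1OCOC)[C@H](O[Si](C)(C)C(C)(C)C)[C@@H](C)CCC#CC
F4 | step 13 | diyne alcohol | CC#C[C@@H](CCCC(OC)OC)c1c(OCOC)cc(cc1OCOC)[C@H](O)[C@@H](C)CCC#CC
F5 | step 13 | N-trichloroacetyl carbamate of F4 | CC#C[C@@H](CCCC(OC)OC)c1c(OCOC)cc(cc1OCOC)[C@H](OC(=O)NC(=O)C(Cl)(Cl)Cl)[C@@H](C)CCC#CC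
F6 | step 13 | diyne carbamate monomer | CC#C[C@@H](CCCC(OC)OC)c1c(OCOC)cc(cc1OCOC)[C@H](OC(N)=O)[C@@H](C)CCC#CC
F7 | step 13 | cyclic 5,18-diyne of the [7.7]paracyclophane | C[C@H]1CCC#C[C@@H](CCCC(OC)OC)c2c(OCOC)cc(cc2OCOC)[C@H](OC(N)=O)[C@@H](C)CCC#C[C@@H](CCCC(OC)OC)c2c(OCOC)cc(cc2OCOC)[C@@H]1OC(N)=O
F8 | step 10 | (2S,3E)-8,8-dimethoxyoct-3-en-2-ol | C[C@H](O)/C=C/CCCC(OC)OC
F9 | step 10 | (2S,3E)-8,8-dimethoxyoct-3-en-2-yl 2-(diphenylphosphino)benzoate | C[C@H](OC(=O)c1ccccc1P(c1ccccc1)c1ccccc1)/C=C/CCCC(OC)OC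
F0 | step 17 | none | none
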